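Assumption: rotation about the two interflavan bonds is treated as free (no atropisomer to control), and (+)-catechin, 3,4,5-tris(benzyloxy)benzoic acid and the reagents named are taken as commercial.

## The problem

The target is the B-type procyanidin trimer epicatechin-(4β→8)-epicatechin 3-O-gallate-(4β→8)-epicatechin 3-O-gallate: three 2R,3R flavan-3-ol units joined by two bonds from C4 of ring C of an upper unit to C8 of ring A of the unit below, with a gallate on O3 of the middle and lower units only. Each interflavan bond must form at C8 and not C6 of a phloroglucinol ring, and on the face of C4 opposite to the C3 oxygen and the C2 aryl group (2,3-cis-3,4-trans). The chain must not grow on, because every unit with a free C8 is a nucleophile and every unit activated at C4 is an electrophile. The middle unit is the crux: it is a nucleophile at C8, an electrophile at C4, and it carries an acyl group on the carbon next to the cationic centre. Stereocontrol can be relayed along ring C: C2 (from the chiral pool) can set C3, and C3 can set C4. The feature that makes the key step possible lies in ring C of the middle unit: C3 bears the galloyloxy group, and the neighbouring C4 is benzylic to ring A with its three oxygens (O1, O5, O7) and bears the bond to C8 of ring A of the lower unit. C3–C4 is therefore the hydroarylated form of the C3=C4 enol gallate of a flavan-3-one, and protonation of that enol ester at C3 gives the same C4 cation that procyanidin couplings use. Interflavan bonds cleave in acid (ipso-protonation at C8), gallate esters and C2 of free phenolic flavanols do not tolerate base, and the free catechol and pyrogallol rings oxidise in air, so the phenols stay benzylated until a final neutral hydrogenolysis.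

## Retrosynthesis

**17 from 16.** The eighteen O–benzyl bonds and one C8–Br bond of the fully protected trimer 16 are cut last, in one hydrogenolysis. Benzyl ethers are the only phenol protection that leaves under neutral conditions compatible with esters and interflavan bonds. The bromine is a cap that the same operation removes.

**16 from 11 and 14.** The C4(top)–C8(middle) bond is cut. The top unit has a free O3 and must be an electrophile only, so it enters as the C8-brominated C4 ether 14, which ionises to cation 15. The dimer 11 has one unhindered nucleophilic carbon (C8 of its upper unit). This cut is placed last, against cutting the lower bond last, so that the precedented coupling is used on the most valuable intermediate and in near-equimolar amounts.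

**11 from 9 and 7 (key).** The C4(middle)–C8(lower) bond and the C3–H bond of the middle unit are cut together. This leads to the enol gallate 9, with no stereocentre at C3 or C4 and no leaving group, and to the protected epicatechin gallate 7. In the forward sense, protonation of 9 at C3 gives cation 10 and C8 of 7 adds to C4. The step must set C3 (from C2) and C4 (from C3), form the bond at C8, and deliver the gallate already in place. Against the neighbouring cut (a C4 ether of a 3-O-acyl flavan), it needs no oxidation at C4, no acylation of a flanked axial alcohol and no stoichiometric activator.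

**9 from 3 and 6.** The enol O–acyl bond is cut. Ketone 3 is deprotonated at C4 to the potassium enolate 8, which is acylated on oxygen by acid chloride 6. The forward reaction must take the C4 proton, not the C2 proton, and must acylate O, not C.

**7 and 14 from 4.** Ester 7 is the acylation product of tetra-O-benzyl-epicatechin 4 with 6. Ether 14 comes from 4 by quinone-mediated alkoxylation at C4 (through cation 12, giving ether 13) followed by bromination at C8. The oxidation is placed before the bromination so that the hydride abstraction is done on the more electron-rich, bromine-free ring, and so that 13 is also at hand as a bromine-free electrophile. Alcohol 4 is the hydride-reduction product of the same ketone 3, so 3 is the single branching point for all three flavan units.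

**3 from 1; 6 from 5.** Ketone 3 is the oxidation product of tetra-O-benzyl-catechin 2, made from (+)-catechin 1. Only C2 of 1 is used as chiral information, since C3 is erased at 3, so the C3 epimer of the feedstock would converge on the same ketone. Acid chloride 6 comes from acid 5.

## Roads not taken

Alternative 1: The most obvious plan cuts the same C4–C8 bonds by ionising C4 ethers throughout. Ether 13 would be acylated with 6 to give the galloylated C4 ether A1. Me3SiOSO2CF3 would then ionise A1 in the presence of an excess of 7 to give 11. This is reliable, and its dimer-stage variant serves as the fallback for step 7. The chosen plan is preferred for three reasons: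
- A1 needs a stoichiometric quinone oxidation and then acylation of an axial alcohol flanked by the C2 aryl and C4 alkoxy groups; 9 is made from 3 in one step.
- It spends a leaving group and an activator per bond, where the chosen step is a catalytic, by-product-free addition.
- It uses C3 as preformed information, where the chosen step creates C3 and C4 together from C2.

Alternative 2: Polarity reversal. The cut is again C4–C8, but with a nucleophilic C8 (bromine–lithium exchange on the lower unit) adding to the C4 ketone A2, followed by ionic deoxygenation of the tertiary benzylic centre. Hydride would enter C4 anti to the C3 oxygen, leaving the aryl group cis to it (4α), which is the wrong configuration. An aryllithium is also incompatible with gallate esters, so both acylations would move to the end, and two extra redox steps per bond are needed.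

Alternative 3: Tether-directed intramolecular coupling. O3 of the electrophile and O3 of the nucleophile would be bridged by a diacid (the glutarate A3), the C4–C8 bond closed as a macrocycle by ionisation at C4, and the tether then removed. This suppresses oligomerisation without excess nucleophile. However, the tether occupies exactly the two oxygens that must carry the gallates, so it costs tether installation, removal and two late acylations. Delivery from O3 through a short bridge would also favour the 3,4-cis face. In the chosen plan the gallate itself is the activating group and stays in the product.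

Key step: step 7

## Route

Step 1
Reactants: 1 (+)-catechin
Product: 2 5,7,3',4'-tetra-O-benzyl-(+)-catechin
Conditions: BnBr (4.4 equiv), K2CO3, DMF, 0 °C to rt, argon
Reagents that add atoms: benzyl bromide BrCc1ccccc1
Why: Williamson etherification; carbonate deprotonates only the four phenols, not the C3 alcohol, and no stereocentre is touched.

Step 2
Reactants: 2 5,7,3',4'-tetra-O-benzyl-(+)-catechin
Product: 3 (2R)-5,7-bis(benzyloxy)-2-[3,4-bis(benzyloxy)phenyl]chroman-3-one
Conditions: Dess–Martin periodinane, wet CH2Cl2, rt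
Reagents that add atoms: none
Why: Dess–Martin oxidation under neutral conditions gives the ketone without enolisation toward C2, so the 2R centre is kept; the C3 configuration of the feedstock is deliberately erased.

Step 3
Reactants: 3 (2R)-5,7-bis(benzyloxy)-2-[3,4-bis(benzyloxy)phenyl]chroman-3-one
Product: 4 5,7,3',4'-tetra-O-benzyl-(−)-epicatechin
Conditions: LiBH(s-Bu)3, LiBr, THF, −78 °C; then H2O
Reagents that add atoms: none
Why: Diastereoselective ketone reduction by a bulky trialkylborohydride; hydride reaches C3 from the face opposite to the C2 aryl group, giving the axial 2,3-cis (3R) alcohol.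

Step 4
Reactants: 5 3,4,5-tris(benzyloxy)benzoic acid
Product: 6 3,4,5-tris(benzyloxy)benzoyl chloride
Conditions: (COCl)2, N,N-dimethylformamide (cat.), CH2Cl2, 0 °C to rt
Reagents that add atoms: oxalyl chloride ClC(=O)C(=O)Cl
Why: Standard acid chloride formation through the chloroiminium species; benzyl ethers are inert.

Step 5
Reactants: 4 5,7,3',4'-tetra-O-benzyl-(−)-epicatechin, 6 3,4,5-tris(benzyloxy)benzoyl chloride
Product: 7 5,7,3',4'-tetra-O-benzyl-(−)-epicatechin 3-O-(3,4,5-tri-O-benzylgallate)
Conditions: Et3N, 4-(dimethylamino)pyridine, CH2Cl2, 0 °C to rt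
Reagents that add atoms: none
Why: Esterification of the axial C3 alcohol by nucleophilic (acylpyridinium) catalysis; no stereocentre changes.

Step 6
Reactants: 3 (2R)-5,7-bis(benzyloxy)-2-[3,4-bis(benzyloxy)phenyl]chroman-3-one, 6 3,4,5-tris(benzyloxy)benzoyl chloride
Product: 9 (2R)-5,7-bis(benzyloxy)-2-[3,4-bis(benzyloxy)phenyl]-2H-chromen-3-yl 3,4,5-tris(benzyloxy)benzoate, via potassium enolate 8 (not isolated)
Conditions: KN(SiMe3)2 (1.1 equiv), THF, −78 °C (3 added to the base); then 6, −78 to −40 °C
Reagents that add atoms: none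
Why: Kinetic deprotonation by the hindered amide at the unhindered C4 methylene rather than the tertiary C2–H (inverse addition keeps base in excess so 8 cannot equilibrate through unreacted ketone), then O-acylation of the potassium enolate by the hard acyl chloride (enol ester formation); C2 is not touched.

Step 7
Reactants: 9 (2R)-5,7-bis(benzyloxy)-2-[3,4-bis(benzyloxy)phenyl]-2H-chromen-3-yl 3,4,5-tris(benzyloxy)benzoate, 7 5,7,3',4'-tetra-O-benzyl-(−)-epicatechin 3-O-(3,4,5-tri-O-benzylgallate)
Product: 11 tetradeca-O-benzyl procyanidin B2 3,3'-di-O-gallate, via C4 benzylic cation 10 (not isolated)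
Conditions: 7 (2.0 equiv), HN(SO2CF3)2 (10 mol%), CH2Cl2, −40 °C; 9 added over 2 h; then Et3N
Reagents that add atoms: none
Why: Proposed new method: protonation of the electron-rich C3=C4 bond of 9 at C3 (the carbon bearing the acyloxy group) gives the 2,4,6-trioxygenated benzylic cation 10, the species that Lewis acids generate from C4 ethers of 3-O-acyl flavan-3-ols, and C8 of ring A of 7 captures it at C4 in a Friedel–Crafts step that returns the proton; the closest known reaction types are the acid-catalysed hydroarylation and dimerisation of 2H-chromenes through their C4 cations and the Lewis-acid C4-arylation of 3-O-acyl-4-alkoxyflavans. No ring of 11 is closed in this step (the five-membered acyloxonium bridge that the gallate carbonyl can form to C4 on the lower face is transient and is reopened by the arene). C3 is controlled by C2: allylic 1,2-strain with the C3 acyloxy group holds the C2 aryl group pseudoaxial on the α face, so the proton reaches C3 from the opposite face, the same face the hydride uses in step 3, giving the 2,3-cis (3R) arrangement. C4 is controlled by C3: the arene adds anti to the now axial C3 acyloxy group (and anti to any acyloxonium bridge), giving the 3,4-trans (4β) bond. Regioselectivity for C8 over C6 of 7 follows from C6 lying between two benzyloxy groups. The step also needs chemoselectivity against self-condensation of 9 through its own C8, hydride transfer from C2–H of 9 to 10, and further arylation of 11; all three involve a second molecule derived from 9 and are held back by adding 9 slowly to an excess of 7, which is recovered.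

Step 8
Reactants: 4 5,7,3',4'-tetra-O-benzyl-(−)-epicatechin
Product: 13 (2R,3R,4S)-5,7-bis(benzyloxy)-2-[3,4-bis(benzyloxy)phenyl]-4-(2-ethoxyethoxy)chroman-3-ol, via C4 cation 12 (not isolated)
Conditions: DDQ (2 equiv), 2-ethoxyethanol (5 equiv), CH2Cl2, rt
Reagents that add atoms: 2-ethoxyethanol CCOCCO
Why: Quinone-mediated benzylic hydride abstraction at C4 of the trioxygenated ring gives cation 12, which the alcohol, present in excess over any free C8 nucleophile, traps anti to the C3 hydroxyl (4β ether); the C4 configuration is immaterial because the centre is ionised again in step 10.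

Step 9
Reactants: 13 (2R,3R,4S)-5,7-bis(benzyloxy)-2-[3,4-bis(benzyloxy)phenyl]-4-(2-ethoxyethoxy)chroman-3-ol
Product: 14 (2R,3R,4S)-8-bromo-5,7-bis(benzyloxy)-2-[3,4-bis(benzyloxy)phenyl]-4-(2-ethoxyethoxy)chroman-3-ol
Conditions: N-bromosuccinimide (1.0 equiv), NaHCO3, CH2Cl2, −78 to 0 °C, dark
Reagents that add atoms: N-bromosuccinimide O=C1CCC(=O)N1Br
Why: Electrophilic aromatic bromination; C8, flanked by O1 and one benzyloxy group, is more accessible than C6 between two benzyloxy groups (the C4 substituent peri to the 5-benzyloxy group crowds C6 further). The reaction liberates only neutral succinimide, so the acid-labile C4 ether and the stereocentres are untouched, and the bromine blocks the only nucleophilic site of the future top unit.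

Step 10
Reactants: 14 (2R,3R,4S)-8-bromo-5,7-bis(benzyloxy)-2-[3,4-bis(benzyloxy)phenyl]-4-(2-ethoxyethoxy)chroman-3-ol, 11 tetradeca-O-benzyl procyanidin B2 3,3'-di-O-gallate
Product: 16 8-bromo-octadeca-O-benzyl trimer, via brominated C4 cation 15 (not isolated)
Conditions: 14 (1.1 equiv), Me3SiOSO2CF3 (0.5 equiv), CH2Cl2, −78 °C; then Et3N
Reagents that add atoms: none
Why: Lewis-acid-mediated Friedel–Crafts C4-arylation of a flavan-3-ol C4 ether; ionisation of 14 gives cation 15, which is attacked by the only unhindered nucleophilic carbon of 11 (C8 of its upper unit) anti to the axial C3 hydroxyl, setting the second 4β (3,4-trans) bond. The C8 bromine of 14 excludes self-condensation, so near-equimolar amounts suffice.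

Step 11
Reactants: 16 8-bromo-octadeca-O-benzyl trimer
Product: 17 epicatechin-(4β→8)-epicatechin 3-O-gallate-(4β→8)-epicatechin 3-O-gallate (CNP0279403.1)
Conditions: H2 (1 atm), Pd(OH)2 on carbon, Et3N (1.1 equiv), THF/MeOH/H2O, rt
Reagents that add atoms: none
Why: Heterogeneous hydrogenolysis cleaves all eighteen benzyl ethers and the aryl C–Br bond in one operation; the amine takes up the HBr that would otherwise cleave interflavan bonds, and esters, C2 centres and interflavan bonds are untouched.

## Compound list

1 | (+)-catechin, (2R,3S)-2-(3,4-dihydroxyphenyl)chromane-3,5,7-triol | O[C@H]1Cc2c(O)cc(O)cc2O[C@@H]1c1ccc(O)c(O)c1 | starting material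
2 | 5,7,3',4'-tetra-O-benzyl-(+)-catechin, (2R,3S)-5,7-bis(benzyloxy)-2-[3,4-bis(benzyloxy)phenyl]chroman-3-ol | O[C@H]1Cc2c(OCc9ccccc9)cc(OCc9ccccc9)cc2O[C@@H]1c1ccc(OCc9ccccc9)c(OCc9ccccc9)c1 | intermediate
3 | (2R)-5,7-bis(benzyloxy)-2-[3,4-bis(benzyloxy)phenyl]chroman-3-one | O=C1Cc2c(OCc9ccccc9)cc(OCc9ccccc9)cc2O[C@@H]1c1ccc(OCc9ccccc9)c(OCc9ccccc9)c1 | intermediate
4 | 5,7,3',4'-tetra-O-benzyl-(−)-epicatechin, (2R,3R)-5,7-bis(benzyloxy)-2-[3,4-bis(benzyloxy)phenyl]chroman-3-ol | O[C@@H]1Cc2c(OCc9ccccc9)cc(OCc9ccccc9)cc2O[C@@H]1c1ccc(OCc9ccccc9)c(OCc9ccccc9)c1 | intermediate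
5 | 3,4,5-tris(benzyloxy)benzoic acid | OC(=O)c1cc(OCc9ccccc9)c(OCc9ccccc9)c(OCc9ccccc9)c1 | starting material
6 | 3,4,5-tris(benzyloxy)benzoyl chloride | ClC(=O)c1cc(OCc9ccccc9)c(OCc9ccccc9)c(OCc9ccccc9)c1 | intermediate
7 | 5,7,3',4'-tetra-O-benzyl-(−)-epicatechin 3-O-(3,4,5-tri-O-benzylgallate), (2R,3R)-5,7-bis(benzyloxy)-2-[3,4-bis(benzyloxy)phenyl]chroman-3-yl 3,4,5-tris(benzyloxy)benzoate | O=C(O[C@@H]1Cc2c(OCc9ccccc9)cc(OCc9ccccc9)cc2O[C@@H]1c1ccc(OCc9ccccc9)c(OCc9ccccc9)c1)c1cc(OCc9ccccc9)c(OCc9ccccc9)c(OCc9ccccc9)c1 | intermediate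
8 | potassium (2R)-5,7-bis(benzyloxy)-2-[3,4-bis(benzyloxy)phenyl]-2H-chromen-3-olate (C3=C4 enolate, not isolated) | [K+].[O-]C1=Cc2c(OCc9ccccc9)cc(OCc9ccccc9)cc2O[C@@H]1c1ccc(OCc9ccccc9)c(OCc9ccccc9)c1 | intermediate
9 | (2R)-5,7-bis(benzyloxy)-2-[3,4-bis(benzyloxy)phenyl]-2H-chromen-3-yl 3,4,5-tris(benzyloxy)benzoate (flav-3-en-3-yl gallate) | O=C(OC1=Cc2c(OCc9ccccc9)cc(OCc9ccccc9)cc2O[C@@H]1c1ccc(OCc9ccccc9)c(OCc9ccccc9)c1)c1cc(OCc9ccccc9)c(OCc9ccccc9)c(OCc9ccccc9)c1 | intermediate
10 | (2R,3R)-5,7-bis(benzyloxy)-2-[3,4-bis(benzyloxy)phenyl]-3-[3,4,5-tris(benzyloxy)benzoyloxy]chroman-4-ylium (2,3-cis C4 cation, not isolated) | O=C(O[C@@H]1[CH+]c2c(OCc9ccccc9)cc(OCc9ccccc9)cc2O[C@@H]1c1ccc(OCc9ccccc9)c(OCc9ccccc9)c1)c1cc(OCc9ccccc9)c(OCc9ccccc9)c(OCc9ccccc9)c1 | intermediate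
11 | tetradeca-O-benzyl procyanidin B2 3,3'-di-O-gallate: [5,7,3',4'-tetra-O-benzyl-epicatechin 3-O-(tri-O-benzylgallate)]-(4β→8)-[5,7,3',4'-tetra-O-benzyl-epicatechin 3-O-(tri-O-benzylgallate)]; both units 2R, 2,3-cis, upper unit 3,4-trans | O=C(O[C@@H]1[C@@H](c2c(OCc9ccccc9)cc(OCc9ccccc9)c3c2O[C@H](c2ccc(OCc9ccccc9)c(OCc9ccccc9)c2)[C@H](OC(=O)c2cc(OCc9ccccc9)c(OCc9ccccc9)c(OCc9ccccc9)c2)C3)c2c(OCc9ccccc9)cc(OCc9ccccc9)cc2O[C@@H]1c1ccc(OCc9ccccc9)c(OCc9ccccc9)c1)c1cc(OCc9ccccc9)c(OCc9ccccc9)c(OCc9ccccc9)c1 | intermediate
12 | (2R,3R)-5,7-bis(benzyloxy)-2-[3,4-bis(benzyloxy)phenyl]-3-hydroxychroman-4-ylium (bromine-free C4 cation, not isolated) | O[C@@H]1[CH+]c2c(OCc9ccccc9)cc(OCc9ccccc9)cc2O[C@@H]1c1ccc(OCc9ccccc9)c(OCc9ccccc9)c1 | intermediate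
13 | (2R,3R,4S)-5,7-bis(benzyloxy)-2-[3,4-bis(benzyloxy)phenyl]-4-(2-ethoxyethoxy)chroman-3-ol (4β ether, trans to the 3-OH) | CCOCCO[C@H]1c2c(OCc9ccccc9)cc(OCc9ccccc9)cc2O[C@H](c2ccc(OCc9ccccc9)c(OCc9ccccc9)c2)[C@@H]1O | intermediate
14 | (2R,3R,4S)-8-bromo-5,7-bis(benzyloxy)-2-[3,4-bis(benzyloxy)phenyl]-4-(2-ethoxyethoxy)chroman-3-ol (8-bromo 4β ether, trans to the 3-OH) | CCOCCO[C@H]1c2c(OCc9ccccc9)cc(OCc9ccccc9)c(Br)c2O[C@H](c2ccc(OCc9ccccc9)c(OCc9ccccc9)c2)[C@@H]1O | intermediate
15 | (2R,3R)-8-bromo-5,7-bis(benzyloxy)-2-[3,4-bis(benzyloxy)phenyl]-3-hydroxychroman-4-ylium (8-bromo C4 cation, not isolated) | O[C@@H]1[CH+]c2c(OCc9ccccc9)cc(OCc9ccccc9)c(Br)c2O[C@@H]1c1ccc(OCc9ccccc9)c(OCc9ccccc9)c1 | intermediate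
16 | [8-bromo-5,7,3',4'-tetra-O-benzyl-epicatechin]-(4β→8)-[5,7,3',4'-tetra-O-benzyl-epicatechin 3-O-(tri-O-benzylgallate)]-(4β→8)-[5,7,3',4'-tetra-O-benzyl-epicatechin 3-O-(tri-O-benzylgallate)]; all C2 R, all 2,3-cis, both interflavan bonds 3,4-trans | O=C(O[C@@H]1[C@@H](c2c(OCc9ccccc9)cc(OCc9ccccc9)c3c2O[C@H](c2ccc(OCc9ccccc9)c(OCc9ccccc9)c2)[C@H](OC(=O)c2cc(OCc9ccccc9)c(OCc9ccccc9)c(OCc9ccccc9)c2)C3)c2c(OCc9ccccc9)cc(OCc9ccccc9)c([C@H]3c4c(OCc9ccccc9)cc(OCc9ccccc9)c(Br)c4O[C@H](c4ccc(OCc9ccccc9)c(OCc9ccccc9)c4)[C@@H]3O)c2O[C@@H]1c1ccc(OCc9ccccc9)c(OCc9ccccc9)c1)c1cc(OCc9ccccc9)c(OCc9ccccc9)c(OCc9ccccc9)c1 | intermediate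
17 | epicatechin-(4β→8)-epicatechin 3-O-gallate-(4β→8)-epicatechin 3-O-gallate (CNP0279403.1) | O=C(O[C@@H]1[C@@H](c2c(O)cc(O)c3c2O[C@H](c2ccc(O)c(O)c2)[C@H](OC(=O)c2cc(O)c(O)c(O)c2)C3)c2c(O)cc(O)c([C@H]3c4c(O)cc(O)cc4O[C@H](c4ccc(O)c(O)c4)[C@@H]3O)c2O[C@@H]1c1ccc(O)c(O)c1)c1cc(O)c(O)c(O)c1 | target

## Step count and risk

Total step count: 11. Longest linear sequence: 7 steps (steps 1, 2, 3, 5, 7, 10, 11; the branch through steps 8 and 9 is equally long).

**Step 7 (key step, proposed new method).** Three things may go wrong: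
- protonation at C3 may be reversible or poorly face-selective, which would lose the 2,3-cis relationship;
- hydride may transfer from C2–H of unreacted 9 to cation 10 (disproportionation);
- acid may ionise the allylic C2–O1 bond of 9 and erode the C2 configuration.

The fallback uses known chemistry and sets out from 13, the bromine-free C4 ether made in step 8. Ionisation of 13 with Me3SiOSO2CF3 at −78 °C in the presence of an excess of 4 gives octa-O-benzyl procyanidin B2 F1. Double acylation of F1 with 6 (Et3N, 4-(dimethylamino)pyridine) comes back to the route at 11.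

**Step 6.** Proton transfer between enolate 8 and unreacted 3 may equilibrate toward the C2 enolate, with loss of the C2 configuration and of the regiochemistry, and acylation may occur at C4 carbon, not at oxygen. The fallback sets out from 3. The kinetic enolate is trapped as it forms (LiN(SiMe3)2 added to 3 and Me3SiCl, THF, −78 °C) as (2R)-5,7-bis(benzyloxy)-2-[3,4-bis(benzyloxy)phenyl]-3-(trimethylsilyloxy)-2H-chromene F2, whose regiochemistry and C2 integrity can be checked. F2 is then acylated on oxygen by 6 on fluoride activation (Bu4N[Ph3SiF2]), coming back to the route at 9.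

**Step 10.** Attack by the hindered C8 of 11 may be slow, so that the acid released re-ionises the interflavan bond of 11 or 16 (cleavage, scrambling) or the free C3 hydroxyl of 14 competes as an oxygen nucleophile. The fallback sets out from 14 and changes the activation principle from an oxophilic Lewis acid to a thiophilic one under non-acidic conditions. Exchange of the C4 ether for a thioether (2-mercaptobenzothiazole, BF3·OEt2) gives (2R,3S,4S)-4-(1,3-benzothiazol-2-ylsulfanyl)-8-bromo-5,7-bis(benzyloxy)-2-[3,4-bis(benzyloxy)phenyl]chroman-3-ol F3. F3 is activated with AgBF4 in THF at 0 °C in the presence of 11 and comes back to the route at 16.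

**Step 11.** HBr released during hydrodebromination while eighteen benzyl ethers are being cleaved may cause acid-induced interflavan cleavage, and bromide may poison the catalyst and leave debenzylation incomplete. The fallback sets out from 16 and separates the two events. Radical hydrodebromination ((Me3Si)3SiH, 2,2'-azobis(isobutyronitrile), toluene, 80 °C) gives the bromine-free octadeca-O-benzyl trimer F4. F4 is hydrogenolysed without amine (H2, Pd(OH)2 on carbon, THF/MeOH/H2O) and comes back to the route at 17.

## Further compounds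

F1 | step 7 | octa-O-benzyl procyanidin B2, [5,7,3',4'-tetra-O-benzyl-epicatechin]-(4β→8)-[5,7,3',4'-tetra-O-benzyl-epicatechin] | O[C@@H]1[C@@H](c2c(OCc9ccccc9)cc(OCc9ccccc9)c3c2O[C@H](c2ccc(OCc9ccccc9)c(OCc9ccccc9)c2)[C@H](O)C3)c2c(OCc9ccccc9)cc(OCc9ccccc9)cc2O[C@@H]1c1ccc(OCc9ccccc9)c(OCc9ccccc9)c1
F2 | step 6 | (2R)-5,7-bis(benzyloxy)-2-[3,4-bis(benzyloxy)phenyl]-3-(trimethylsilyloxy)-2H-chromene | C[Si](C)(C)OC1=Cc2c(OCc9ccccc9)cc(OCc9ccccc9)cc2O[C@@H]1c1ccc(OCc9ccccc9)c(OCc9ccccc9)c1
F3 | step 10 | (2R,3S,4S)-4-(1,3-benzothiazol-2-ylsulfanyl)-8-bromo-5,7-bis(benzyloxy)-2-[3,4-bis(benzyloxy)phenyl]chroman-3-ol | c1ccc2sc(nc2c1)S[C@H]1c2c(OCc9ccccc9)cc(OCc9ccccc9)c(Br)c2O[C@H](c2ccc(OCc9ccccc9)c(OCc9ccccc9)c2)[C@@H]1O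
F4 | step 11 | [5,7,3',4'-tetra-O-benzyl-epicatechin]-(4β→8)-[5,7,3',4'-tetra-O-benzyl-epicatechin 3-O-(tri-O-benzylgallate)]-(4β→8)-[5,7,3',4'-tetra-O-benzyl-epicatechin 3-O-(tri-O-benzylgallate)] | O=C(O[C@@H]1[C@@H](c2c(OCc9ccccc9)cc(OCc9ccccc9)c3c2O[C@H](c2ccc(OCc9ccccc9)c(OCc9ccccc9)c2)[C@H](OC(=O)c2cc(OCc9ccccc9)c(OCc9ccccc9)c(OCc9ccccc9)c2)C3)c2c(OCc9ccccc9)cc(OCc9ccccc9)c([C@H]3c4c(OCc9ccccc9)cc(OCc9ccccc9)cc4O[C@H](c4ccc(OCc9ccccc9)c(OCc9ccccc9)c4)[C@@H]3O)c2O[C@@H]1c1ccc(OCc9ccccc9)c(OCc9ccccc9)c1)c1cc(OCc9ccccc9)c(OCc9ccccc9)c(OCc9ccccc9)c1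
A1 | alternative 1 | (2R,3R,4S)-5,7-bis(benzyloxy)-2-[3,4-bis(benzyloxy)phenyl]-4-(2-ethoxyethoxy)chroman-3-yl 3,4,5-tris(benzyloxy)benzoate | CCOCCO[C@H]1c2c(OCc9ccccc9)cc(OCc9ccccc9)cc2O[C@H](c2ccc(OCc9ccccc9)c(OCc9ccccc9)c2)[C@@H]1OC(=O)c1cc(OCc9ccccc9)c(OCc9ccccc9)c(OCc9ccccc9)c1
A2 | alternative 2 | (2R,3S)-5,7-bis(benzyloxy)-2-[3,4-bis(benzyloxy)phenyl]-3-[(tert-butyldimethylsilyl)oxy]chroman-4-one | O=C1c2c(OCc9ccccc9)cc(OCc9ccccc9)cc2O[C@H](c2ccc(OCc9ccccc9)c(OCc9ccccc9)c2)[C@@H]1O[Si](C)(C)C(C)(C)C
A3 | alternative 3 | (2R,3R,4S)-5,7-bis(benzyloxy)-2-[3,4-bis(benzyloxy)phenyl]-4-(2-ethoxyethoxy)chroman-3-yl (2R,3R)-5,7-bis(benzyloxy)-2-[3,4-bis(benzyloxy)phenyl]chroman-3-yl pentanedioate | CCOCCO[C@H]1c2c(OCc9ccccc9)cc(OCc9ccccc9)cc2O[C@H](c2ccc(OCc9ccccc9)c(OCc9ccccc9)c2)[C@@H]1OC(=O)CCCC(=O)O[C@@H]1Cc2c(OCc9ccccc9)cc(OCc9ccccc9)cc2O[C@@H]1c1ccc(OCc9ccccc9)c(OCc9ccccc9)c1
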